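**Retrosynthetic overview**

- The target is the 2,3-trans flavan-3-ol (2R,3S) with a geranyl chain at C5′. The last disconnections are the four MOM ethers and then the geranyl chain (aryllithium allylation of a C5′ bromide).
- The C3 hydroxyl comes from hydroboration–oxidation of a (2S)-2-aryl-2H-chromene on the face opposite the C2 aryl group, which fixes the 2,3-trans relation.
- Ring C and the C2–C1′ bond come from the key step: a chlorocyclopropane fused to the 2,3-bond of a benzofuran opens to the 5,7-dioxygenated chromenylium ion (furan ring plus one carbon gives the pyran ring), and a ring-B aryl boronate captures it at C2 under chiral diol control.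
- Enabling feature: C3 of ring C is a lone CH between the oxygen-bound C2 and the benzylic C4, so ring C is the furan ring of a benzofuran (O1, C2, C4, C4a, C8a) plus one inserted carbon. O1 and the electron-rich ring A stabilise the cation that the opening leaves across C2–C3–C4.
- Ring order: ring A and the furan ring arrive with 4,6-dihydroxy-1-benzofuran-3(2H)-one, then the cyclopropane, then ring C by expansion. Ring B arrives from 3-bromocatechol.

Key step: step 7

Assumption: the route is written for the tartramide diol enantiomer that gives the (S)-chromene in step 7.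

**Route**

Step 1
Reactants: 1 4,6-dihydroxy-1-benzofuran-3(2H)-one
Product: 2 4,6-bis(methoxymethoxy)-1-benzofuran-3(2H)-one
Conditions: MOMCl, iPr2NEt, DMF, 0 °C → rt
Reagents that add atoms: chloromethyl methyl ether (MOMCl) COCCl
Why: Phenoxide O-alkylation with a chloromethyl ether (methoxymethyl ether formation); the amine base ionises the two phenols but not the ketone alpha position, so the C2 methylene should stay untouched.

Step 2
Reactants: 2 4,6-bis(methoxymethoxy)-1-benzofuran-3(2H)-one
Product: 4 4,6-bis(methoxymethoxy)-1-benzofuran, via dihydrobenzofuran-3-ol 3 (not isolated)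
Conditions: NaBH4, MeOH/THF, 0 °C; then pyridinium p-toluenesulfonate (cat.), toluene, 50 °C
Reagents that add atoms: none
Why: Borohydride reduction of the aryl ketone, then acid-catalysed dehydration of the benzylic alcohol through the cation stabilised by O1 and ring A, should give the aromatic benzofuran (reduction–elimination); the MOM ethers tolerate the weak acid in an aprotic solvent.

Step 3
Reactants: 4 4,6-bis(methoxymethoxy)-1-benzofuran
Product: 5 1-chloro-4,6-bis(methoxymethoxy)-1a,6b-dihydro-1H-cyclopropa[b][1]benzofuran (racemic; cis-fused; chlorine endo)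
Conditions: CH2Cl2, MeLi, Et2O, −40 → −20 °C; cold aq. NaHCO3; used at once
Reagents that add atoms: dichloromethane ClCCl
Why: Carbenoid cyclopropanation: the electrophilic chlorocarbenoid LiCHCl2 adds to the enol-ether-like C2=C3 bond, the most nucleophilic pi bond of 4; cis fusion is forced and the carbenoid is expected to favour the endo (syn) chloride, the epimer that can ionise later, while the racemic nature of 5 is of no consequence because its stereocentres vanish in step 7.

Step 4
Reactants: 6 3-bromobenzene-1,2-diol (3-bromocatechol)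
Product: 7 1-bromo-2,3-bis(methoxymethoxy)benzene
Conditions: MOMCl, iPr2NEt, CH2Cl2, 0 °C → rt
Reagents that add atoms: chloromethyl methyl ether (MOMCl) COCCl
Why: Phenol O-alkylation of both catechol hydroxyls (methoxymethyl ether formation) gives ethers that tolerate the later organolithium step and stabilise the neighbouring aryllithium.

Step 5
Reactants: 7 1-bromo-2,3-bis(methoxymethoxy)benzene
Product: 8 2-[3-bromo-4,5-bis(methoxymethoxy)phenyl]-4,4,5,5-tetramethyl-1,3,2-dioxaborolane
Conditions: [Ir(OMe)(cod)]2 (cat.), 4,4′-di-tert-butyl-2,2′-bipyridine (cat.), B2pin2, THF, 80 °C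
Reagents that add atoms: bis(pinacolato)diboron CC1(C)OB(OC1(C)C)B1OC(C)(C)C(C)(C)O1
Why: Iridium-catalysed aromatic C–H borylation is sterically controlled and should occur only at C5, the one C–H without an ortho substituent, which is para to the central oxygen and becomes C1′; the aryl bromide is kept.

Step 6
Reactants: 8 2-[3-bromo-4,5-bis(methoxymethoxy)phenyl]-4,4,5,5-tetramethyl-1,3,2-dioxaborolane
Product: 10 diethyl [3-bromo-4,5-bis(methoxymethoxy)phenyl]boronate, via arylboronic acid 9 (not isolated)
Conditions: NaIO4, NH4OAc, acetone/H2O, rt; then EtOH, toluene, azeotropic distillation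
Reagents that add atoms: ethanol CCO
Why: Periodate removes the pinacol ester by oxidising the released diol, and azeotropic esterification with ethanol gives the exchange-labile diethyl boronate that can take up the chiral diol (boronate ester exchange).

Step 7
Reactants: 5 1-chloro-4,6-bis(methoxymethoxy)-1a,6b-dihydro-1H-cyclopropa[b][1]benzofuran, 10 diethyl [3-bromo-4,5-bis(methoxymethoxy)phenyl]boronate
Product: 14 (2S)-2-[3-bromo-4,5-bis(methoxymethoxy)phenyl]-5,7-bis(methoxymethoxy)-2H-chromene, via sodium aryltriethoxyborate 11 (not isolated), via chromenylium chloride 12 (not isolated), via 2-ethoxy-2H-chromene 13 (not isolated)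
Conditions: 10, NaOEt, THF, rt; add 5, EtOAc, 0 °C → rt; then N,N′-dibenzyltartramide (10 mol %; the enantiomer that gives the (S)-chromene, chosen by trial), Yb(OTf)3 (5 mol %), −40 → 4 °C, dark
Reagents that add atoms: none
Why: Proposed new method: on warming, the endo chloride of 5 leaves in a disrotatory cyclopropyl-to-allyl cation opening that breaks the shared C1a–C6b bond, so the carbenoid carbon becomes C3 and the aromatic 5,7-dioxygenated chromenylium ion 12 results; ethoxide transfer from borate 11 parks it as acetal 13 beside NaCl and boronate 10, and Yb(OTf)3 with the chiral diol then re-ionises 13 and transfers the aryl group from the diol-bound boronate to C2 inside the contact ion pair. The closest known reaction types are the halocarbene ring expansion of benzofurans and indoles (Ciamician–Dennstedt type) and the chiral diol/lanthanide triflate-catalysed addition of boronates to 2-alkoxy-2H-chromenes; new is feeding the cation directly from the cyclopropane. Ring C is not closed by a cyclisation: it arises from the five-membered ring by one-carbon ring expansion through electrocyclic opening of the fused cyclopropane. The C2 stereocentre is set by the chiral diol on boron (catalyst control), and both enantiomers of racemic 5 converge because the cation is planar. The step needs attack at C2 and not C4, which the oxocarbenium character of C2 and the peri 5-OMOM group beside C4 should secure, and it needs cleavage of the internal cyclopropane bond, which the chloride on the apex carbon dictates.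

Step 8
Reactants: 14 (2S)-2-[3-bromo-4,5-bis(methoxymethoxy)phenyl]-5,7-bis(methoxymethoxy)-2H-chromene
Product: 16 (2R,3S)-2-[3-bromo-4,5-bis(methoxymethoxy)phenyl]-5,7-bis(methoxymethoxy)-3,4-dihydro-2H-chromen-3-ol, via flavan-3-ylborane 15 (not isolated)
Conditions: BH3·THF, THF, 0 °C → rt; then NaOH (aq.), H2O2, 0 °C
Reagents that add atoms: hydrogen peroxide OO
Why: Hydroboration–oxidation: borane adds syn to the styrene-type C3=C4 bond on the face opposite the C2 aryl group with boron at C3, away from the ring-A carbon and its peri 5-OMOM group, and oxidation with retention should give the 2,3-trans alcohol, so C3 (S) is set by substrate control from C2, as is established for flav-3-enes.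

Step 9
Reactants: 16 (2R,3S)-2-[3-bromo-4,5-bis(methoxymethoxy)phenyl]-5,7-bis(methoxymethoxy)-3,4-dihydro-2H-chromen-3-ol, 17 geranyl bromide ((2E)-1-bromo-3,7-dimethylocta-2,6-diene)
Product: 19 (2R,3S)-2-{3-[(2E)-3,7-dimethylocta-2,6-dien-1-yl]-4,5-bis(methoxymethoxy)phenyl}-5,7-bis(methoxymethoxy)-3,4-dihydro-2H-chromen-3-ol, via dilithio derivative 18 (not isolated)
Conditions: n-BuLi (2.2 equiv), THF, −78 °C; CuBr·SMe2 (cat.), 17, −78 → −20 °C
Reagents that add atoms: none
Why: Deprotonation of the hydroxyl and bromine–lithium exchange give an aryllithium stabilised by the neighbouring OMOM group, and its copper-catalysed SN2 allylation with geranyl bromide should form the C5′–CH2 bond with the E alkene kept (aryllithium allylation); the lithium alkoxide is too poor a nucleophile to compete at low temperature.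

Step 10
Reactants: 19 (2R,3S)-2-{3-[(2E)-3,7-dimethylocta-2,6-dien-1-yl]-4,5-bis(methoxymethoxy)phenyl}-5,7-bis(methoxymethoxy)-3,4-dihydro-2H-chromen-3-ol
Product: 20 (2R,3S)-2-{3-[(2E)-3,7-dimethylocta-2,6-dien-1-yl]-4,5-dihydroxyphenyl}-3,4-dihydro-2H-chromene-3,5,7-triol
Conditions: HCl (2 M aq.), MeOH, 40 °C, argon
Reagents that add atoms: none
Why: Acid-catalysed acetal exchange with methanol removes the four aryl MOM ethers as dimethoxymethane; dilute acid at mild temperature should leave the trisubstituted alkenes, the benzylic ether at C2 and both stereocentres untouched.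

**Compound list**

1 | 4,6-dihydroxy-1-benzofuran-3(2H)-one | O=C1COc2cc(O)cc(O)c12 | starting material
2 | 4,6-bis(methoxymethoxy)-1-benzofuran-3(2H)-one | O=C1COc2cc(OCOC)cc(OCOC)c12 | intermediate
3 | 4,6-bis(methoxymethoxy)-2,3-dihydro-1-benzofuran-3-ol (racemic) | OC1COc2cc(OCOC)cc(OCOC)c12 | intermediate
4 | 4,6-bis(methoxymethoxy)-1-benzofuran | COCOc1cc(OCOC)c2ccoc2c1 | intermediate
5 | 1-chloro-4,6-bis(methoxymethoxy)-1a,6b-dihydro-1H-cyclopropa[b][1]benzofuran (racemic; cis-fused; chlorine endo; one enantiomer drawn) | COCOc1cc(OCOC)c2[C@@H]3[C@H](Cl)[C@@H]3Oc2c1 | intermediate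
6 | 3-bromobenzene-1,2-diol | Oc1cccc(Br)c1O | starting material
7 | 1-bromo-2,3-bis(methoxymethoxy)benzene | COCOc1cccc(Br)c1OCOC | intermediate
8 | 2-[3-bromo-4,5-bis(methoxymethoxy)phenyl]-4,4,5,5-tetramethyl-1,3,2-dioxaborolane | COCOc1cc(B2OC(C)(C)C(C)(C)O2)cc(Br)c1OCOC | intermediate
9 | [3-bromo-4,5-bis(methoxymethoxy)phenyl]boronic acid | COCOc1cc(B(O)O)cc(Br)c1OCOC | intermediate
10 | diethyl [3-bromo-4,5-bis(methoxymethoxy)phenyl]boronate | CCOB(OCC)c1cc(Br)c(OCOC)c(OCOC)c1 | intermediate
11 | sodium [3-bromo-4,5-bis(methoxymethoxy)phenyl]triethoxyborate | [Na+].CCO[B-](OCC)(OCC)c1cc(Br)c(OCOC)c(OCOC)c1 | intermediate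
12 | 5,7-bis(methoxymethoxy)chromenylium chloride | [Cl-].COCOc1cc(OCOC)c2ccc[o+]c2c1 | intermediate
13 | 2-ethoxy-5,7-bis(methoxymethoxy)-2H-chromene (racemic) | CCOC1C=Cc2c(OCOC)cc(OCOC)cc2O1 | intermediate
14 | (2S)-2-[3-bromo-4,5-bis(methoxymethoxy)phenyl]-5,7-bis(methoxymethoxy)-2H-chromene | COCOc1cc([C@H]2Oc3cc(OCOC)cc(OCOC)c3C=C2)cc(Br)c1OCOC | intermediate
15 | [(2S,3S)-2-[3-bromo-4,5-bis(methoxymethoxy)phenyl]-5,7-bis(methoxymethoxy)-3,4-dihydro-2H-chromen-3-yl]borane (2,3-trans) | COCOc1cc([C@H]2Oc3cc(OCOC)cc(OCOC)c3C[C@@H]2B)cc(Br)c1OCOC | intermediate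
16 | (2R,3S)-2-[3-bromo-4,5-bis(methoxymethoxy)phenyl]-5,7-bis(methoxymethoxy)-3,4-dihydro-2H-chromen-3-ol | COCOc1cc([C@H]2Oc3cc(OCOC)cc(OCOC)c3C[C@@H]2O)cc(Br)c1OCOC | intermediate
17 | geranyl bromide, (2E)-1-bromo-3,7-dimethylocta-2,6-diene | CC(C)=CCC/C(C)=C/CBr | starting material
18 | dilithio derivative of 16 (lithium 3-alkoxide; aryllithium in place of bromine) | COCOc1cc([C@H]2Oc3cc(OCOC)cc(OCOC)c3C[C@@H]2O[Li])cc([Li])c1OCOC | intermediate
19 | (2R,3S)-2-{3-[(2E)-3,7-dimethylocta-2,6-dien-1-yl]-4,5-bis(methoxymethoxy)phenyl}-5,7-bis(methoxymethoxy)-3,4-dihydro-2H-chromen-3-ol | CC(C)=CCC/C(C)=C/Cc1cc([C@H]2Oc3cc(OCOC)cc(OCOC)c3C[C@@H]2O)cc(OCOC)c1OCOC | intermediate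
20 | (2R,3S)-2-{3-[(2E)-3,7-dimethylocta-2,6-dien-1-yl]-4,5-dihydroxyphenyl}-3,4-dihydro-2H-chromene-3,5,7-triol | CC(C)=CCC/C(C)=C/Cc1cc([C@H]2Oc3cc(O)cc(O)c3C[C@@H]2O)cc(O)c1O | target

**Step count and risks**

Total steps: 10. Longest linear sequence: 7 steps (steps 4, 5, 6, 7, 8, 9, 10 from 3-bromocatechol; the branch from 1 through steps 1, 2, 3, 7, 8, 9, 10 is equally long).

Steps most likely to fail:

1. Step 7 (Proposed new method). The aryl group may be transferred inside the first chromenylium–borate ion pair before the chiral diol is engaged, which would erode the enantioselectivity. Chloride may also attack a MOM group of the cation, and the exo chloride will not ionise. Fallback with known chemistry, setting out from 5 and 10 and returning at 14: chloride 5 is warmed in ethanol over K2CO3 (the known alcohol capture of the ring-opened cation) and the 2-ethoxy-2H-chromene 13 is isolated. Then 13 and boronate 10 are combined with the tartramide diol and Yb(OTf)3 in EtOAc at −40 °C (the known boronate addition to chromene acetals) to give 14. This fallback makes no compound outside the compound list (F0).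

2. Step 3. The endo chloride may ionise while the organolithium is still present, so that the cation is captured by methyl transfer. The endo/exo ratio may be unfavourable, and lithiation of the benzofuran or carbenoid attack on ring A may compete. Fallback setting out from 4 and returning at 13: dibromocarbene (CHBr3, KOtBu, pentane, −20 °C) adds to 4 to give 1,1-dibromo-4,6-bis(methoxymethoxy)-1a,6b-dihydro-1H-cyclopropa[b][1]benzofuran F1, in which one bromine is endo by necessity. Warming in ethanol over K2CO3 gives 3-bromo-2-ethoxy-5,7-bis(methoxymethoxy)-2H-chromene F2. Palladium-catalysed formate hydrogenolysis of the vinyl bromide (Pd(PPh3)4, HCO2Na, DMF, 80 °C) gives acetal 13, which is carried to 14 by the catalysed addition of boronate 10 described in the first fallback.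

3. Step 9. The aryllithium may be protonated before it is allylated, giving the debrominated flavanol. Allylation may occur at the tertiary terminus of the allyl unit (branched isomer), or the alkoxide may be O-allylated. Fallback setting out from 16 and returning at 19: Miyaura borylation of 16 (Pd(dppf)Cl2, B2pin2, KOAc, dioxane, 80 °C) gives the aryl pinacol boronate F3. Palladium-catalysed allyl–aryl Suzuki–Miyaura coupling of F3 with geranyl bromide 17 (Pd(PPh3)4, K2CO3, THF/H2O, 50 °C), which is expected to favour the unbranched E product, gives 19.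

Further compounds
F0 | step 7 | none | none
F1 | step 3 | 1,1-dibromo-4,6-bis(methoxymethoxy)-1a,6b-dihydro-1H-cyclopropa[b][1]benzofuran (racemic; cis-fused) | COCOc1cc(OCOC)c2[C@@H]3C(Br)(Br)[C@@H]3Oc2c1
F2 | step 3 | 3-bromo-2-ethoxy-5,7-bis(methoxymethoxy)-2H-chromene (racemic) | CCOC1Oc2cc(OCOC)cc(OCOC)c2C=C1Br
F3 | step 9 | (2R,3S)-2-[3,4-bis(methoxymethoxy)-5-(4,4,5,5-tetramethyl-1,3,2-dioxaborolan-2-yl)phenyl]-5,7-bis(methoxymethoxy)-3,4-dihydro-2H-chromen-3-ol | COCOc1cc([C@H]2Oc3cc(OCOC)cc(OCOC)c3C[C@@H]2O)cc(B4OC(C)(C)C(C)(C)O4)c1OCOC
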